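The constants are invented; no experiment stands behind them.

A small charge of substrate can leave by two paths, and the next run hangs on which path takes most of it.

    substrate + coupling partner → intermediate A (k1 = 4.37 /M/min)
    third reagent + intermediate B → target (k2 = 0.354 /M/min)
    substrate + second reagent → side product (k3 = 1.01 /M/min)
    gas ⇌ coupling partner, rate k4*(csat - [coupling partner]) (k4 = 3.52 /min, csat = 12 mM)
    second reagent + intermediate A → intermediate B (k5 = 0.0274 /M/min)

in all of them: substrate 0.10 M; gas 12 mM (held); time 2.5 h

| run | second reagent | third reagent | remark |
|---|---|---|---|
| cedar | 0.950 equiv (fed, over 1.5 h) | 1.10 equiv | all else is in the flask from the start; the feed brings no volume worth counting |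
| alder | 0.950 equiv | 1.10 equiv (fed, over 1.5 h) | all else is in the flask from the start; the feed brings no volume worth counting |
| larch | 0.950 equiv | 1.10 equiv | everything together at the start |

* the flask that comes out highest in share of target in target plus side product, or "all alike" when all lie within 1.5 percentage points (cedar / alder / larch / all alike)
* share of target in target plus side product at the end, cedar
* share of target in target plus side product at the end, alder
* share of target in target plus side product at the end, larch

- at the start none of coupling partner is dissolved
- run time (cedar): 2.5 h

We choose by the fork at substrate. Gas transfer takes about 0.284 min, far shorter than the coupling lifetime below, so we hold coupling partner at saturation and follow the fraction of substrate left.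

Coupling lifetime of substrate, the inverse of 4.37 /M/min × 12 mM: 19.1 min

Crossover level, 4.37 /M/min × 12 mM / 1.01 /M/min: 51.9 mM

The crossover level is the concentration of second reagent at which substrate goes equally to intermediate A and to side product. Third reagent does not enter it, so we expect alder and larch to split alike.

Both open at 95.0 mM of second reagent, above the crossover level, with 64.7% of substrate turning to side product at first.

In cedar second reagent enters by the feed, so we reckon when the amount fed reaches the crossover level:

Feed rate: 1.06 mM/min

Time to reach the crossover level: 49.2 min

Substrate left then, by coupling alone: 7.58%

After one coupling lifetime the feed has brought 20.1 mM, so we reckon about 27.9% of substrate going to side product in cedar. Our reckoning stops there and gives no share of target. Its decision is to feed second reagent in the next run and to charge third reagent at the start.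

The forecast also picks cedar, with 35% for cedar, 8.1% for alder and 8.2% for larch, on the ground that in cedar fed second reagent “stays low while substrate is consumed”.

The simulation gives cedar as highest, with 37.8% for cedar, 7.71% for alder and 7.76% for larch. Side product ended at 17.6% in cedar, below our 27.9%, and at 56.5% in alder. At 1.25 h in cedar, second reagent stood at 57.6 mM, above the crossover level, with substrate down to 0.290%. The neighbour of cedar charged with 3.80 equiv of second reagent reckons to the crossover level in 12.3 min, with 52.5% of substrate left by coupling alone, and it ended with 38.9% side product.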